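**Retrosynthetic overview**
- Target ⇐ removal of a C3 spiro-dithiane blocking group ⇐ bicyclo[3.3.1]nonane made by a cation–enol cyclisation: a C8 tertiary cation is trapped by the acyl-bearing carbon C1 of a dearomatised acylphloroglucinol (C1–C8 bond, ring A), the same bond the prenylation–cyclisation of the farnesylated acylphloroglucinol makes in the plant.
- Cyclisation precursor ⇐ C5–C6 bond by reductive alkylation of the blocked acylphloroglucinol with a β-hydroxy aldehyde that already carries C7 (prenyl) and the C8 carbinol.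
- Aldehyde ⇐ (2E,6E)-farnesol by Sharpless epoxidation and prenyl-copper opening at C2 (sets C7 and the absolute configuration).
- Blocked ring ⇐ phlorisobutyrophenone ⇐ phloroglucinol + isobutyryl chloride; the dithiane keeps C5 sp3 (so the ring can bridge and does not simply close a chroman) and removes C3 as a competing nucleophile.
- Ring order: ring B (the polyketide phloroglucinol ring) first, ring A second, in the single ring-forming step.

Assumption: atom labels C1–C9 follow the bicyclo[3.3.1]nonane numbering of the target (C1 acyl bridgehead, C5 H bridgehead, C7 prenyl, C8 quaternary), which makes the target (1R,5R,7S,8R); enolised triketones are drawn as one tautomer.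

**Route**

Step 1
Reactants: 1 phloroglucinol (benzene-1,3,5-triol); 2 isobutyryl chloride (2-methylpropanoyl chloride)
Product: 3 phlorisobutyrophenone [2-methyl-1-(2,4,6-trihydroxyphenyl)propan-1-one]
Conditions: AlCl3 (3.5 equiv), PhNO2/CH2Cl2, 0 → 45 °C; aq HCl
Reagents that add atoms: none
Why: Friedel–Crafts acylation of the strongly activated triphenol stops after one acyl group because the chelated ketone deactivates the ring; no stereocentre is formed.

Step 2
Reactants: 3 phlorisobutyrophenone; 4 trimethylene dithiotosylate [S,S'-propane-1,3-diyl bis(4-methylbenzenesulfonothioate)]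
Product: 6 spiro-dithiane-blocked triketone [9,11-dihydroxy-8-(2-methylpropanoyl)-1,5-dithiaspiro[5.5]undeca-8,10-dien-7-one], via aryl thioether thiosulfonate 5 (not isolated)
Conditions: 4 (1.0 equiv) added over 4 h to 3 (1.5 equiv), Et3N (2.2 equiv), MeCN, 0 °C → rt
Reagents that add atoms: none
Why: Proposed new method: the free ring CH of 3 (reacting like the methylene of a 1,3-diketone) is sulfenylated by one thiosulfonate terminus to give 5, whose tethered second terminus can reach only the same carbon, so an ipso-sulfenylation closes the spiro-1,3-dithiane and dearomatises the ring, leaving one CH2-type carbon (C5) and making C3 quaternary; the closest known reaction type is the dithianation of active methylene groups of 1,3-dicarbonyl compounds with trimethylene dithiotosylate as a removable blocking group, and slow addition to excess 3 limits double blocking.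

Step 3
Reactants: 7 (2E,6E)-farnesol
Product: 8 (2R,3R)-2,3-epoxyfarnesol [[(2R,3R)-3-[(3E)-4,8-dimethylnona-3,7-dien-1-yl]-3-methyloxiran-2-yl]methanol]
Conditions: Ti(OiPr)4 (10 mol%), D-(−)-diethyl tartrate (12 mol%), t-BuOOH (2 equiv), 4 Å MS, CH2Cl2, −20 °C
Reagents that add atoms: tert-butyl hydroperoxide, CC(C)(C)OO
Why: Sharpless asymmetric epoxidation is specific for the allylic-alcohol alkene among the three trisubstituted alkenes, and the D-(−)-tartrate ligand delivers oxygen to the face that gives the (2R,3R)-epoxide (typically ≥90% ee), which carries the absolute configuration of the whole synthesis.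

Step 4
Reactants: 8 (2R,3R)-2,3-epoxyfarnesol; 9 prenylmagnesium chloride (3-methylbut-2-en-1-ylmagnesium chloride, commercial THF solution)
Product: 11 (2S,3R,6E)-3,7,11-trimethyl-2-(3-methylbut-2-en-1-yl)dodeca-6,10-diene-1,3-diol, via lithium alkoxide 10 (not isolated)
Conditions: n-BuLi (1.0 equiv), THF, −78 °C; then 9 (2.0 equiv), CuI (20 mol%), −40 → 0 °C; aq NH4Cl
Reagents that add atoms: none
Why: Copper-catalysed SN2 opening of the 2,3-epoxy alkoxide by the allylic Grignard reagent takes place at C2 (farnesol numbering) because C3 is fully substituted, and the prenyl unit couples at its primary carbon, so inversion at C2 sets the future C7 as S while the tertiary carbinol carbon is untouched.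

Step 5
Reactants: 11 the diol; 6 spiro-dithiane-blocked triketone
Product: 14 cyclisation precursor [9,11-dihydroxy-10-[(2S,3R,6E)-3-hydroxy-3,7,11-trimethyl-2-(3-methylbut-2-en-1-yl)dodeca-6,10-dien-1-yl]-8-(2-methylpropanoyl)-1,5-dithiaspiro[5.5]undeca-8,10-dien-7-one], via aldehyde 12 (not isolated), via alkylidene triketone 13 (not isolated)
Conditions: TEMPO (10 mol%), PhI(OAc)2 (1.05 equiv), CH2Cl2, 0 °C → rt; after the oxidant is consumed 6 (1.2 equiv), Hantzsch ester (1.3 equiv), L-proline (5 mol%), 0 °C → rt
Reagents that add atoms: none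
Why: TEMPO/PhI(OAc)2 oxidises only the primary alcohol, and aldehyde 12 then undergoes a three-component reductive alkylation (Knoevenagel condensation at the only CH2-type carbon of 6, then immediate Hantzsch-ester conjugate reduction of alkylidene 13), which should be fast enough to preserve the C7 centre; the ring carbon C5 stays enolised and is not yet stereogenic.

Step 6
Reactants: 14 cyclisation precursor
Product: 16 dithiane-blocked bicycle [(1S,5S,7S,8R)-8-[(3E)-4,8-dimethylnona-3,7-dien-1-yl]-8-methyl-7-(3-methylbut-2-en-1-yl)-1-(2-methylpropanoyl)spiro[bicyclo[3.3.1]nonane-3,2'-[1,3]dithiane]-2,4,9-trione], via tertiary carbocation 15 (not isolated)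
Conditions: Ca(NTf2)2 (5 mol%), nBu4NPF6 (5 mol%), HFIP/CH2Cl2 (1:1), −20 → 0 °C; then Et3N
Reagents that add atoms: none
Why: Proposed new method: the Lewis-acid-activated tertiary alcohol ionises in HFIP to carbocation 15, which is captured by the acyl-bearing carbon C1 of the dearomatised triketone (C5 is sp3 so the ring can bridge, C3 is quaternary so only C1 can close a six-membered ring, and reversible O-alkylation drains to the C–C product) through a chair with the C7 prenyl group equatorial, which sets C1 and C5, while C8 is set by the larger dienyl chain taking the pseudo-equatorial site anti to C6 and the methyl the pseudo-axial one (a modest preference, estimated at about 4:1, minor C8 epimer removed by chromatography); the closest known reaction type is the biomimetic cationic cyclisation of dearomatised prenylated acylphloroglucinols to bicyclo[3.3.1]nonane-2,4,9-triones.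

Step 7
Reactants: 16 dithiane-blocked bicycle
Product: 17 (1R,5R,7S,8R)-8-[(3E)-4,8-dimethylnona-3,7-dien-1-yl]-4-hydroxy-8-methyl-7-(3-methylbut-2-en-1-yl)-1-(2-methylpropanoyl)bicyclo[3.3.1]non-3-ene-2,9-dione
Conditions: Raney Ni (W-2, acetone-deactivated, washed neutral), THF/EtOH, 0 °C → rt
Reagents that add atoms: none
Why: Raney nickel hydrogenolysis cleaves both C–S bonds of the dithioketal (the classical removal of a dithiane blocking group from an active methylene), the freed C3 methylene enolises to the vinylogous acid of the natural product, deactivated catalyst at low temperature should spare the three trisubstituted alkenes, and none of the four stereocentres can epimerise.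

**Compound list**

1 | phloroglucinol (benzene-1,3,5-triol) | Oc1cc(O)cc(O)c1 | starting material
2 | isobutyryl chloride | CC(C)C(Cl)=O | starting material
3 | phlorisobutyrophenone, 2-methyl-1-(2,4,6-trihydroxyphenyl)propan-1-one | CC(C)C(=O)c1c(O)cc(O)cc1O | intermediate
4 | trimethylene dithiotosylate, S,S'-propane-1,3-diyl bis(4-methylbenzenesulfonothioate) | Cc1ccc(cc1)S(=O)(=O)SCCCSS(=O)(=O)c1ccc(C)cc1 | starting material
5 | aryl thioether thiosulfonate, S-{3-[(2,4,6-trihydroxy-3-(2-methylpropanoyl)phenyl)sulfanyl]propyl} 4-methylbenzenesulfonothioate | CC(C)C(=O)c1c(O)cc(O)c(SCCCSS(=O)(=O)c2ccc(C)cc2)c1O | intermediate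
6 | spiro-dithiane-blocked triketone, 9,11-dihydroxy-8-(2-methylpropanoyl)-1,5-dithiaspiro[5.5]undeca-8,10-dien-7-one (dithiane carbon = C3, ring CH = C5, acyl carbon = C1) | CC(C)C(=O)C1=C(O)C=C(O)C2(SCCCS2)C1=O | intermediate
7 | (2E,6E)-farnesol | CC(C)=CCC/C(C)=C/CC/C(C)=C/CO | starting material
8 | (2R,3R)-2,3-epoxyfarnesol, [(2R,3R)-3-[(3E)-4,8-dimethylnona-3,7-dien-1-yl]-3-methyloxiran-2-yl]methanol | OC[C@H]1O[C@]1(C)CC/C=C(\C)CCC=C(C)C | intermediate
9 | prenylmagnesium chloride (3-methylbut-2-en-1-ylmagnesium chloride) | CC(C)=CC[Mg]Cl | starting material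
10 | lithium alkoxide of 8 | [Li+].[O-]C[C@H]1O[C@]1(C)CC/C=C(\C)CCC=C(C)C | intermediate
11 | (2S,3R,6E)-3,7,11-trimethyl-2-(3-methylbut-2-en-1-yl)dodeca-6,10-diene-1,3-diol | OC[C@H](CC=C(C)C)[C@](C)(O)CC/C=C(\C)CCC=C(C)C | intermediate
12 | (2R,3R,6E)-3-hydroxy-3,7,11-trimethyl-2-(3-methylbut-2-en-1-yl)dodeca-6,10-dienal (same spatial arrangement at C2 as in 11) | O=C[C@H](CC=C(C)C)[C@](C)(O)CC/C=C(\C)CCC=C(C)C | intermediate
13 | alkylidene triketone, 9-hydroxy-10-[(2S,3R,6E)-3-hydroxy-3,7,11-trimethyl-2-(3-methylbut-2-en-1-yl)dodeca-6,10-dien-1-ylidene]-8-(2-methylpropanoyl)-1,5-dithiaspiro[5.5]undec-8-ene-7,11-dione (exocyclic C=C geometry not defined) | CC(C)C(=O)C1=C(O)C(=C[C@H](CC=C(C)C)[C@](C)(O)CC/C=C(\C)CCC=C(C)C)C(=O)C2(SCCCS2)C1=O | intermediate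
14 | cyclisation precursor, 9,11-dihydroxy-10-[(2S,3R,6E)-3-hydroxy-3,7,11-trimethyl-2-(3-methylbut-2-en-1-yl)dodeca-6,10-dien-1-yl]-8-(2-methylpropanoyl)-1,5-dithiaspiro[5.5]undeca-8,10-dien-7-one | CC(C)C(=O)C1=C(O)C(C[C@H](CC=C(C)C)[C@](C)(O)CC/C=C(\C)CCC=C(C)C)=C(O)C2(SCCCS2)C1=O | intermediate
15 | tertiary carbocation formed from 14 by loss of hydroxide at the side-chain carbinol carbon (C8) | CC(C)C(=O)C1=C(O)C(C[C@H](CC=C(C)C)[C+](C)CC/C=C(\C)CCC=C(C)C)=C(O)C2(SCCCS2)C1=O | intermediate
16 | dithiane-blocked bicycle, (1S,5S,7S,8R)-8-[(3E)-4,8-dimethylnona-3,7-dien-1-yl]-8-methyl-7-(3-methylbut-2-en-1-yl)-1-(2-methylpropanoyl)spiro[bicyclo[3.3.1]nonane-3,2'-[1,3]dithiane]-2,4,9-trione (same spatial arrangement as the target; C1 and C5 descriptors change only through the priority of sulfur) | CC(C)=CCC/C(C)=C/CC[C@]1(C)[C@@H](CC=C(C)C)C[C@H]2C(=O)[C@]1(C(=O)C(C)C)C(=O)C3(SCCCS3)C2=O | intermediate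
17 | (1R,5R,7S,8R)-8-[(3E)-4,8-dimethylnona-3,7-dien-1-yl]-4-hydroxy-8-methyl-7-(3-methylbut-2-en-1-yl)-1-(2-methylpropanoyl)bicyclo[3.3.1]non-3-ene-2,9-dione | CC(C)=CCC/C(C)=C/CC[C@]1(C)[C@@H](CC=C(C)C)C[C@H]2C(=O)[C@]1(C(=O)C(C)C)C(=O)C=C2O | target

**Totals and fallbacks**

Total steps: 7. Longest linear sequence: 5 steps (7 → 8 → 11 → 14 → 16 → 17; the branch from 1 is equally long).

Step 6 is the most likely to fail, because carbocation 15 can lose a proton, give a low C8 ratio or stop at O-alkylation. The fallback replaces the free cation by a stereospecific epoxide opening. It sets out from 7: Sharpless epoxidation with L-(+)-diethyl tartrate gives (2S,3S)-2,3-epoxyfarnesol F1, Dess–Martin oxidation gives the epoxy aldehyde F2, and reductive alkylation of 6 with F2 and Hantzsch ester gives the epoxide-bearing triketone F3. BF3·OEt2 at −78 °C then lets C1 open the epoxide at its tertiary carbon with inversion, which sets C8, C1 and C5 together and leaves an equatorial hydroxyl at C7 in the hydroxy bicycle F4. The alcohol is converted into its O-phenyl thionocarbonate F5 (PhOC(S)Cl, pyridine), which reacts with stannyl radicals much faster than the dialkyl dithioketal. Radical allylation (allyltributylstannane, AIBN) delivers the allyl group to the open exo face to give the 7-allyl bicycle F6, and cross-metathesis with 2-methylbut-2-ene (second-generation Grubbs catalyst) gives 16, where the route is rejoined.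

Step 2 is the second risk, because the ipso-sulfenylation that closes the spiro ring is untested on a phloroglucinol and double blocking can compete. The fallback builds the blocked ring by a polyketide-type double Claisen condensation instead of sulfenylating the arene. It sets out from 2: acylation of the lithium enolate of acetone with 2 gives 5-methylhexane-2,4-dione F7, whose dianion (LDA, THF) is condensed with diethyl 1,3-dithiane-2,2-dicarboxylate F8 (made from diethyl oxomalonate and propane-1,3-dithiol with BF3·OEt2). The terminal carbanion acylates first and the central carbon then closes the ring on the second ester, which gives 6 directly and rejoins the route there.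

Step 4 is the third risk, because a prenyl-metal can couple through its tertiary carbon and the hindered C2 opening can be slow. The fallback makes the prenyl group by metathesis instead of delivering it as a prenyl-metal. It sets out from 8: allylmagnesium bromide with CuI opens the epoxide at C2 without any α/γ ambiguity to give the allyl diol F9, and cross-metathesis of its terminal alkene with 2-methylbut-2-ene (second-generation Grubbs catalyst) gives 11, where the route is rejoined.

**Further compounds**

F1 | step 6 | (2S,3S)-2,3-epoxyfarnesol, [(2S,3S)-3-[(3E)-4,8-dimethylnona-3,7-dien-1-yl]-3-methyloxiran-2-yl]methanol | OC[C@@H]1O[C@@]1(C)CC/C=C(\C)CCC=C(C)C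
F2 | step 6 | epoxy aldehyde, (2R,3S)-3-[(3E)-4,8-dimethylnona-3,7-dien-1-yl]-3-methyloxirane-2-carbaldehyde | O=C[C@@H]1O[C@@]1(C)CC/C=C(\C)CCC=C(C)C
F3 | step 6 | epoxide-bearing triketone, 10-{[(2S,3S)-3-[(3E)-4,8-dimethylnona-3,7-dien-1-yl]-3-methyloxiran-2-yl]methyl}-9,11-dihydroxy-8-(2-methylpropanoyl)-1,5-dithiaspiro[5.5]undeca-8,10-dien-7-one | CC(C)C(=O)C1=C(O)C(C[C@@H]2O[C@@]2(C)CC/C=C(\C)CCC=C(C)C)=C(O)C2(SCCCS2)C1=O
F4 | step 6 | hydroxy bicycle, (1S,5S,7S,8S)-8-[(3E)-4,8-dimethylnona-3,7-dien-1-yl]-7-hydroxy-8-methyl-1-(2-methylpropanoyl)spiro[bicyclo[3.3.1]nonane-3,2'-[1,3]dithiane]-2,4,9-trione | CC(C)=CCC/C(C)=C/CC[C@]1(C)[C@@H](O)C[C@H]2C(=O)[C@]1(C(=O)C(C)C)C(=O)C3(SCCCS3)C2=O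
F5 | step 6 | O-phenyl thionocarbonate of F4 at the C7 oxygen, (1S,5S,7S,8S) | CC(C)=CCC/C(C)=C/CC[C@]1(C)[C@@H](OC(=S)Oc3ccccc3)C[C@H]2C(=O)[C@]1(C(=O)C(C)C)C(=O)C3(SCCCS3)C2=O
F6 | step 6 | 7-allyl bicycle, (1S,5S,7S,8R)-8-[(3E)-4,8-dimethylnona-3,7-dien-1-yl]-8-methyl-1-(2-methylpropanoyl)-7-(prop-2-en-1-yl)spiro[bicyclo[3.3.1]nonane-3,2'-[1,3]dithiane]-2,4,9-trione | CC(C)=CCC/C(C)=C/CC[C@]1(C)[C@@H](CC=C)C[C@H]2C(=O)[C@]1(C(=O)C(C)C)C(=O)C3(SCCCS3)C2=O
F7 | step 2 | 5-methylhexane-2,4-dione | CC(C)C(=O)CC(C)=O
F8 | step 2 | diethyl 1,3-dithiane-2,2-dicarboxylate | CCOC(=O)C1(C(=O)OCC)SCCCS1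
F9 | step 4 | allyl diol, (2S,3R,6E)-3,7,11-trimethyl-2-(prop-2-en-1-yl)dodeca-6,10-diene-1,3-diol | OC[C@H](CC=C)[C@](C)(O)CC/C=C(\C)CCC=C(C)C
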